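**Retrosynthetic overview**

1. The strategy rests on one feature: in the fused pyranone ring A (O5, C4, C3a, C7a, C7, C6) the carbonyl C4 and its α-carbon C3a, together with C3, C2 and O1 of the dihydrofuran, are the atoms of a γ-butyrolactone (O1–C2–C3–C3a–C4=O) that carries the aryl group on C2 and the future ring B on C3, trans.
2. Last disconnections: O-demethylation; ring B from a gold-catalysed 6-endo cyclisation of a tert-butyl 3-oxo-4-ynoate grown on an ethynyl group at C3.
3. Key disconnection: ring A and the dihydrofuran from an α-acetyl butyrolactone and a cinnamic Weinreb amide (C6–C7 by dianion acylation, C4–O5 by translactonisation, O1–C7a by cyclodehydration).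
4. The trans lactone (C2 and C3 set) comes from a syn-selective SE2′ addition of an axially chiral allenylstannane to veratraldehyde, since the syn homopropargylic alcohol is the one that lactonises to the trans lactone; the stannane comes from a propargylic alcohol made by asymmetric transfer hydrogenation.
5. Ring order: the sacrificial butyrolactone first, then ring A and the dihydrofuran together, then ring B.

Key step: step 8

Assumption: atom numbers follow the 2,3-dihydro-4H-furo[3,2-c]pyran-4-one core (O1, C2, C3, C3a, C4, O5, C6, C7, C7a); the sense of induction in step 2 is assigned by analogy with simpler alkynyl ketones and would be checked before step 3.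

**Route**

Step 1
Reactants: 1 ethyl 3-(trimethylsilyl)prop-2-ynoate; 2 ethyl acetate
Product: 3 ethyl 3-oxo-5-(trimethylsilyl)pent-4-ynoate
Conditions: LiN(iPr)2 (2.2 equiv), 2 (2.2 equiv), THF, −78 °C; then 1; AcOH quench
Reagents that add atoms: none
Why: Crossed Claisen condensation in which the lithium enolate of ethyl acetate adds 1,2 to the propiolate (the silyl group shields the β-carbon from conjugate addition) and a second equivalent of enolate deprotonates the β-keto ester, which stops over-addition.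

Step 2
Reactants: 3 ethyl 3-oxo-5-(trimethylsilyl)pent-4-ynoate
Product: 4 ethyl (R)-3-hydroxy-5-(trimethylsilyl)pent-4-ynoate
Conditions: RuCl[(R,R)-TsDPEN](p-cymene) (1 mol %), HCO2H/Et3N (5:2), CH2Cl2, rt
Reagents that add atoms: none
Why: Noyori asymmetric transfer hydrogenation of an alkynyl ketone, a reaction type that tolerates the β-keto ester; the alkyne sits under the η6-arene of the divalent ruthenium hydride, so the (R,R)-ligand should set the (R)-carbinol.

Step 3
Reactants: 4 ethyl (R)-3-hydroxy-5-(trimethylsilyl)pent-4-ynoate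
Product: 5 ethyl (R)-3-(methanesulfonyloxy)-5-(trimethylsilyl)pent-4-ynoate
Conditions: MsCl, Et3N, CH2Cl2, −78 °C; cold work-up, used at once
Reagents that add atoms: methanesulfonyl chloride, CS(=O)(=O)Cl
Why: Standard sulfonylation of a propargylic alcohol with retention; low temperature and immediate use avoid E1cB loss of the β-sulfonate from the ester.

Step 4
Reactants: 5 ethyl (R)-3-(methanesulfonyloxy)-5-(trimethylsilyl)pent-4-ynoate
Product: 6 ethyl (aS)-5-(tributylstannyl)-5-(trimethylsilyl)penta-3,4-dienoate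
Conditions: Bu3SnH, LiN(iPr)2, THF, 0 °C; CuBr·SMe2, −78 °C; then 5, −78 °C
Reagents that add atoms: tributyltin hydride, CCCC[SnH](CCCC)CCCC
Why: Anti SN2′ displacement of a propargylic sulfonate by a stannylcopper reagent, the standard route to enantioenriched allenylstannanes, should transfer the carbinol chirality to the allene axis (silyl-capped propargylic sulfonates are known to react SN2′ with organocopper reagents).

Step 5
Reactants: 6 ethyl (aS)-5-(tributylstannyl)-5-(trimethylsilyl)penta-3,4-dienoate; 7 3,4-dimethoxybenzaldehyde (veratraldehyde)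
Product: 9 (4R,5S)-5-(3,4-dimethoxyphenyl)-4-[(trimethylsilyl)ethynyl]dihydrofuran-2(3H)-one, via syn hydroxy ester 8 (not isolated)
Conditions: BF3·OEt2 (2 equiv), CH2Cl2, −78 °C; aqueous work-up; then PPTS (10 mol %), PhMe, 50 °C
Reagents that add atoms: none
Why: BF3-promoted SE2′ addition of a chiral allenylstannane through an open antiperiplanar transition state, in which attack anti to tin sets C3 from the allene axis and the syn topicity (aryl turned away from the CH2CO2Et arm) sets C2; mild acid lactonisation with retention at both centres should then give the trans lactone, because the syn alcohol and the trans lactone have the same relative configuration.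

Step 6
Reactants: 9 (4R,5S)-5-(3,4-dimethoxyphenyl)-4-[(trimethylsilyl)ethynyl]dihydrofuran-2(3H)-one
Product: 10 (4R,5S)-3-acetyl-5-(3,4-dimethoxyphenyl)-4-[(trimethylsilyl)ethynyl]dihydrofuran-2(3H)-one (C3 epimers and enol)
Conditions: LiN(iPr)2 (1.15 equiv), THF, −78 °C; MeC(O)N(OMe)Me, −78 → −20 °C; AcOH
Reagents that add atoms: N-methoxy-N-methylacetamide, CC(=O)N(C)OC
Why: C-acylation of a lactone lithium enolate with a Weinreb amide, whose chelated tetrahedral intermediate prevents proton transfer from the β-dicarbonyl product; the new C3 centre is epimerisable and is erased in step 8.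

Step 7
Reactants: 7 3,4-dimethoxybenzaldehyde (veratraldehyde); 11 diethyl {2-[methoxy(methyl)amino]-2-oxoethyl}phosphonate
Product: 12 (E)-3-(3,4-dimethoxyphenyl)-N-methoxy-N-methylprop-2-enamide
Conditions: NaH, THF, 0 °C → rt
Reagents that add atoms: none
Why: Horner–Wadsworth–Emmons olefination with a stabilised amide phosphonate should give the (E)-cinnamic Weinreb amide.

Step 8
Reactants: 10 (4R,5S)-3-acetyl-5-(3,4-dimethoxyphenyl)-4-[(trimethylsilyl)ethynyl]dihydrofuran-2(3H)-one; 12 (E)-3-(3,4-dimethoxyphenyl)-N-methoxy-N-methylprop-2-enamide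
Product: 15 (2S,3R)-2-(3,4-dimethoxyphenyl)-6-[(E)-3,4-dimethoxystyryl]-3-[(trimethylsilyl)ethynyl]-2,3-dihydro-4H-furo[3,2-c]pyran-4-one, via triketide lactone 13 (not isolated), via hydroxypyranone 14 (not isolated)
Conditions: LiN(iPr)2 (2.3 equiv), THF, −78 °C; 12, −78 → −30 °C; AcOH; then DBU (1.2 equiv), PhMe, 50 °C; then camphorsulfonic acid (1.5 equiv), 4 Å MS, 50 °C
Reagents that add atoms: none
Why: Proposed new method: LiN(iPr)2 forms the 1,3-dicarbonyl dianion of 10, whose terminal carbanion (C7) adds 1,2 to Weinreb amide 12 through a chelated tetrahedral intermediate and gives, on quench, the lactone-bound triketide 13 (bond C6–C7), as in the known acylation of acetoacetate dianions. DBU then turns the C6/C7a diketone into its enolate, whose C6 oxygen attacks the lactone carbonyl C4 (6-exo-trig acyl transfer, ring A, bond C4–O5) and expels the C2 alkoxide, pulled forward by the acidic, aromatic 4-hydroxy-2-pyranone anion of 14; this is the DBU lactonisation of 3,5-diketo esters run with a lactone in the role of the ester. After acidification the freed C2 hydroxyl adds to the C7a carbonyl of the pyran-2,4-dione tautomer (5-exo-trig hemiketal) and water is lost (dihydrofuran ring, bond O1–C7a), the counterpart of the acid rearrangement of α-acyl-γ-butyrolactones to 4,5-dihydrofuran-3-carboxylates. No stereocentre is made: C2 and C3 come unchanged from 10 because the C2–O1 bond is not broken on this path and C3 carries no acidic hydrogen, while C3a becomes planar. The step needs acylation at the terminal and not the internal carbanion (secured by the higher basicity and lower hindrance of the terminal site and by the 1,2-selectivity of the Weinreb amide), closure of the hydroxyl on C7a and not on C4 (the 4-alkoxy-2-pyranone is the thermodynamic isomer and the hemiketals interconvert under acid), and the trans geometry (should the electron-rich benzylic C2–O bond ionise, re-closure anti to the C3 substituent returns the same isomer).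

Step 9
Reactants: 15 (2S,3R)-2-(3,4-dimethoxyphenyl)-6-[(E)-3,4-dimethoxystyryl]-3-[(trimethylsilyl)ethynyl]-2,3-dihydro-4H-furo[3,2-c]pyran-4-one
Product: 16 (2S,3S)-2-(3,4-dimethoxyphenyl)-6-[(E)-3,4-dimethoxystyryl]-3-ethynyl-2,3-dihydro-4H-furo[3,2-c]pyran-4-one
Conditions: Bu4NF/AcOH (1:1), THF, 0 °C
Reagents that add atoms: none
Why: Fluoride protodesilylation of an alkynylsilane, buffered with acetic acid so that the medium stays non-basic and neither C3–H nor the pyranone is touched.

Step 10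
Reactants: 16 (2S,3S)-2-(3,4-dimethoxyphenyl)-6-[(E)-3,4-dimethoxystyryl]-3-ethynyl-2,3-dihydro-4H-furo[3,2-c]pyran-4-one
Product: 17 3-[(2S,3S)-2-(3,4-dimethoxyphenyl)-6-[(E)-3,4-dimethoxystyryl]-4-oxo-2,3-dihydro-4H-furo[3,2-c]pyran-3-yl]prop-2-ynal
Conditions: DMF (5 equiv), LiN(SiMe3)2 (1.1 equiv), THF, −78 °C; inverse quench into cold aqueous AcOH
Reagents that add atoms: N,N-dimethylformamide, CN(C)C=O
Why: Formylation of a lithium acetylide with DMF, using a non-nucleophilic amide base on the kinetically most acidic sp C–H with the electrophile already present, so that the acetylide is trapped as the hemiaminal alkoxide before it can attack a pyranone.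

Step 11
Reactants: 17 3-[(2S,3S)-2-(3,4-dimethoxyphenyl)-6-[(E)-3,4-dimethoxystyryl]-4-oxo-2,3-dihydro-4H-furo[3,2-c]pyran-3-yl]prop-2-ynal
Product: 18 tert-butyl 5-[(2S,3S)-2-(3,4-dimethoxyphenyl)-6-[(E)-3,4-dimethoxystyryl]-4-oxo-2,3-dihydro-4H-furo[3,2-c]pyran-3-yl]-3-hydroxypent-4-ynoate (carbinol epimers)
Conditions: BrZnCH2CO2tBu (1.5 equiv), THF, −20 → 0 °C; 1 M HCl
Reagents that add atoms: (2-tert-butoxy-2-oxoethyl)zinc bromide, CC(C)(C)OC(=O)C[Zn]Br
Why: Reformatsky 1,2-addition of a zinc ester enolate to an ynal; the reagent is too weakly basic to remove the now vinylogously acidic C3–H and does not attack the pyranone, and the new carbinol centre is removed in step 12.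

Step 12
Reactants: 18 tert-butyl 5-[(2S,3S)-2-(3,4-dimethoxyphenyl)-6-[(E)-3,4-dimethoxystyryl]-4-oxo-2,3-dihydro-4H-furo[3,2-c]pyran-3-yl]-3-hydroxypent-4-ynoate
Product: 19 tert-butyl 5-[(2S,3S)-2-(3,4-dimethoxyphenyl)-6-[(E)-3,4-dimethoxystyryl]-4-oxo-2,3-dihydro-4H-furo[3,2-c]pyran-3-yl]-3-oxopent-4-ynoate
Conditions: Dess–Martin periodinane, CH2Cl2, 0 °C → rt
Reagents that add atoms: none
Why: Dess–Martin oxidation of a propargylic alcohol to the ynone under neutral conditions, the usual way to tert-butyl 3-oxo-4-ynoates.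

Step 13
Reactants: 19 tert-butyl 5-[(2S,3S)-2-(3,4-dimethoxyphenyl)-6-[(E)-3,4-dimethoxystyryl]-4-oxo-2,3-dihydro-4H-furo[3,2-c]pyran-3-yl]-3-oxopent-4-ynoate
Product: 20 (2S,3S)-2-(3,4-dimethoxyphenyl)-6-[(E)-3,4-dimethoxystyryl]-3-(4-hydroxy-2-oxo-2H-pyran-6-yl)-2,3-dihydro-4H-furo[3,2-c]pyran-4-one (tetra-O-methylhypholomine B)
Conditions: Ph3PAuNTf2 (5 mol %), CH2Cl2/AcOH, rt
Reagents that add atoms: none
Why: Gold-catalysed (monovalent gold) 6-endo-dig cyclisation of a tert-butyl 3-oxo-4-ynoate, in which the ester carbonyl oxygen adds to the activated alkyne carbon remote from the ketone, the oxocarbenium ion loses isobutene and protodeauration gives ring B; the trans relation of aryl and alkynyl groups rules out hydroarylation.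

Step 14
Reactants: 20 (2S,3S)-2-(3,4-dimethoxyphenyl)-6-[(E)-3,4-dimethoxystyryl]-3-(4-hydroxy-2-oxo-2H-pyran-6-yl)-2,3-dihydro-4H-furo[3,2-c]pyran-4-one
Product: 21 hypholomine B, (2S,3S)-2-(3,4-dihydroxyphenyl)-6-[(E)-3,4-dihydroxystyryl]-3-(4-hydroxy-2-oxo-2H-pyran-6-yl)-2,3-dihydro-4H-furo[3,2-c]pyran-4-one
Conditions: BBr3 (10 equiv), CH2Cl2, −78 → 0 °C; ice-water
Reagents that add atoms: none
Why: Lewis-acid cleavage of the four aryl methyl ethers with BBr3, a reaction type used on methylated styrylpyranones and on trans-2-aryl-2,3-dihydrobenzofurans; a transient opening of the C2–O1 bond would re-close to the more stable trans isomer.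

**Compound list**

1 | ethyl 3-(trimethylsilyl)prop-2-ynoate | CCOC(=O)C#C[Si](C)(C)C | starting material
2 | ethyl acetate | CCOC(C)=O | starting material
3 | ethyl 3-oxo-5-(trimethylsilyl)pent-4-ynoate | CCOC(=O)CC(=O)C#C[Si](C)(C)C | intermediate
4 | ethyl (R)-3-hydroxy-5-(trimethylsilyl)pent-4-ynoate | CCOC(=O)C[C@@H](O)C#C[Si](C)(C)C | intermediate
5 | ethyl (R)-3-(methanesulfonyloxy)-5-(trimethylsilyl)pent-4-ynoate | CCOC(=O)C[C@@H](OS(C)(=O)=O)C#C[Si](C)(C)C | intermediate
6 | ethyl (aS)-5-(tributylstannyl)-5-(trimethylsilyl)penta-3,4-dienoate | CCOC(=O)CC([H])=[C@@]=C([Si](C)(C)C)[Sn](CCCC)(CCCC)CCCC | intermediate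
7 | 3,4-dimethoxybenzaldehyde (veratraldehyde) | COc1ccc(C=O)cc1OC | starting material
8 | ethyl (3R)-3-[(S)-(3,4-dimethoxyphenyl)(hydroxy)methyl]-5-(trimethylsilyl)pent-4-ynoate (syn) | CCOC(=O)C[C@H](C#C[Si](C)(C)C)[C@H](O)c1ccc(OC)c(OC)c1 | intermediate
9 | (4R,5S)-5-(3,4-dimethoxyphenyl)-4-[(trimethylsilyl)ethynyl]dihydrofuran-2(3H)-one (trans) | O=C1C[C@H](C#C[Si](C)(C)C)[C@@H](c2ccc(OC)c(OC)c2)O1 | intermediate
10 | (4R,5S)-3-acetyl-5-(3,4-dimethoxyphenyl)-4-[(trimethylsilyl)ethynyl]dihydrofuran-2(3H)-one (C3 epimers) | CC(=O)C1[C@H](C#C[Si](C)(C)C)[C@@H](c2ccc(OC)c(OC)c2)OC1=O | intermediate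
11 | diethyl {2-[methoxy(methyl)amino]-2-oxoethyl}phosphonate | CCOP(=O)(CC(=O)N(C)OC)OCC | starting material
12 | (E)-3-(3,4-dimethoxyphenyl)-N-methoxy-N-methylprop-2-enamide | COc1ccc(/C=C/C(=O)N(C)OC)cc1OC | intermediate
13 | (4R,5S)-5-(3,4-dimethoxyphenyl)-3-[(E)-5-(3,4-dimethoxyphenyl)-3-oxopent-4-enoyl]-4-[(trimethylsilyl)ethynyl]dihydrofuran-2(3H)-one | COc1ccc(/C=C/C(=O)CC(=O)C2[C@H](C#C[Si](C)(C)C)[C@@H](c3ccc(OC)c(OC)c3)OC2=O)cc1OC | intermediate
14 | 3-[(1S,2R)-1-(3,4-dimethoxyphenyl)-1-hydroxy-4-(trimethylsilyl)but-3-yn-2-yl]-6-[(E)-3,4-dimethoxystyryl]-4-hydroxy-2H-pyran-2-one | COc1ccc(/C=C/c2cc(O)c([C@H](C#C[Si](C)(C)C)[C@H](O)c3ccc(OC)c(OC)c3)c(=O)o2)cc1OC | intermediate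
15 | (2S,3R)-2-(3,4-dimethoxyphenyl)-6-[(E)-3,4-dimethoxystyryl]-3-[(trimethylsilyl)ethynyl]-2,3-dihydro-4H-furo[3,2-c]pyran-4-one (trans) | C[Si](C)(C)C#C[C@H]1c2c(cc(/C=C/c3ccc(OC)c(OC)c3)oc2=O)O[C@@H]1c1ccc(OC)c(OC)c1 | intermediate
16 | (2S,3S)-2-(3,4-dimethoxyphenyl)-6-[(E)-3,4-dimethoxystyryl]-3-ethynyl-2,3-dihydro-4H-furo[3,2-c]pyran-4-one | C#C[C@H]1c2c(cc(/C=C/c3ccc(OC)c(OC)c3)oc2=O)O[C@@H]1c1ccc(OC)c(OC)c1 | intermediate
17 | 3-[(2S,3S)-2-(3,4-dimethoxyphenyl)-6-[(E)-3,4-dimethoxystyryl]-4-oxo-2,3-dihydro-4H-furo[3,2-c]pyran-3-yl]prop-2-ynal | O=CC#C[C@H]1c2c(cc(/C=C/c3ccc(OC)c(OC)c3)oc2=O)O[C@@H]1c1ccc(OC)c(OC)c1 | intermediate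
18 | tert-butyl 5-[(2S,3S)-2-(3,4-dimethoxyphenyl)-6-[(E)-3,4-dimethoxystyryl]-4-oxo-2,3-dihydro-4H-furo[3,2-c]pyran-3-yl]-3-hydroxypent-4-ynoate (carbinol epimers) | CC(C)(C)OC(=O)CC(O)C#C[C@H]1c2c(cc(/C=C/c3ccc(OC)c(OC)c3)oc2=O)O[C@@H]1c1ccc(OC)c(OC)c1 | intermediate
19 | tert-butyl 5-[(2S,3S)-2-(3,4-dimethoxyphenyl)-6-[(E)-3,4-dimethoxystyryl]-4-oxo-2,3-dihydro-4H-furo[3,2-c]pyran-3-yl]-3-oxopent-4-ynoate | CC(C)(C)OC(=O)CC(=O)C#C[C@H]1c2c(cc(/C=C/c3ccc(OC)c(OC)c3)oc2=O)O[C@@H]1c1ccc(OC)c(OC)c1 | intermediate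
20 | (2S,3S)-2-(3,4-dimethoxyphenyl)-6-[(E)-3,4-dimethoxystyryl]-3-(4-hydroxy-2-oxo-2H-pyran-6-yl)-2,3-dihydro-4H-furo[3,2-c]pyran-4-one | O=c1cc(O)cc([C@H]2c3c(cc(/C=C/c4ccc(OC)c(OC)c4)oc3=O)O[C@@H]2c2ccc(OC)c(OC)c2)o1 | intermediate
21 | hypholomine B | O=c1cc(O)cc([C@H]2c3c(cc(/C=C/c4ccc(O)c(O)c4)oc3=O)O[C@@H]2c2ccc(O)c(O)c2)o1 | target

**Step count**

Total: 14 steps. Longest linear sequence: 13 steps (steps 1–6 and 8–14); step 7 is a one-step side branch.

**Steps most likely to fail**

Step 8 (proposed new method). The acyl transfer from the butyrolactone to the enol oxygen may stall. The tricarbonyl chain may also lose water towards the linear 2-alkoxy-4-pyranone, or the benzylic C2–O bond may ionise and eliminate across C2–C3. The fallback uses only established reactions; it sets out from hydroxy ester 8, taken through a cold work-up before it lactonises, and comes back at 15. Silylation (tBuMe2SiOTf, 2,6-lutidine, CH2Cl2, −78 °C) should give ethyl (3R)-3-[(S)-(tert-butyldimethylsilyloxy)(3,4-dimethoxyphenyl)methyl]-5-(trimethylsilyl)pent-4-ynoate F1. Enolate acetylation as in step 6 should give ethyl (3R)-2-acetyl-3-[(S)-(tert-butyldimethylsilyloxy)(3,4-dimethoxyphenyl)methyl]-5-(trimethylsilyl)pent-4-ynoate F2. Its dianion (LiN(iPr)2, 2.2 equiv) would be acylated with 12 to ethyl (3R)-3-[(S)-(tert-butyldimethylsilyloxy)(3,4-dimethoxyphenyl)methyl]-2-[(E)-5-(3,4-dimethoxyphenyl)-3-oxopent-4-enoyl]-5-(trimethylsilyl)pent-4-ynoate F3. DBU in warm toluene, the routine lactonisation of open-chain 3,5-diketo esters, should close 3-[(1S,2R)-1-(tert-butyldimethylsilyloxy)-1-(3,4-dimethoxyphenyl)-4-(trimethylsilyl)but-3-yn-2-yl]-6-[(E)-3,4-dimethoxystyryl]-4-hydroxy-2H-pyran-2-one F4 with loss of ethanol. HF·pyridine would then free the benzylic alcohol to give 14, and the acid cyclodehydration of 3-(2-hydroxyalkyl)-4-hydroxy-2-pyranones (camphorsulfonic acid, 4 Å MS) would close the dihydrofuran to 15.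

Step 5. Facial discrimination of the aldehyde in the open transition state may be poor, which would erode the syn selectivity; the allenylstannane may also isomerise to its propargylic form under BF3. The fallback changes to a closed transition state and an invertive ring closure; it sets out from keto ester 3 and comes back at lactone 9. Reduction as in step 2 but with the (S,S)-ligand should give ethyl (S)-3-hydroxy-5-(trimethylsilyl)pent-4-ynoate F5, and sulfonylation as in step 3 gives ethyl (S)-3-(methanesulfonyloxy)-5-(trimethylsilyl)pent-4-ynoate F6. With Pd(OAc)2/PPh3 (zerovalent palladium formed in the flask) and Et2Zn in THF at −20 °C, F6 should form an allenylzinc reagent that adds to 7 through a cyclic SE2′ transition state. This addition is syn to the metal, which is why the other enantiomer of the sulfonate is needed to reach the same C3 configuration. It should give the anti adduct ethyl (3R)-3-[(R)-(3,4-dimethoxyphenyl)(hydroxy)methyl]-5-(trimethylsilyl)pent-4-ynoate F7. Activation of the benzylic hydroxyl (MsCl, Et3N, −20 °C → rt) then lets the ester carbonyl close on the benzylic carbon with inversion, anti to the alkynyl group, to give trans lactone 9.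

Step 10. Deprotonation at C3 may compete and be followed by β-elimination of the ring oxygen O1, or the acetylide may add to a pyranone carbonyl. The fallback avoids any strongly basic acetylide; it sets out from alkyne 16 and comes back at keto ester 19, bypassing 17 and 18. Warming 16 with Bu3SnOMe (PhMe, 60 °C, methanol removed) should give (2S,3R)-2-(3,4-dimethoxyphenyl)-6-[(E)-3,4-dimethoxystyryl]-3-[(tributylstannyl)ethynyl]-2,3-dihydro-4H-furo[3,2-c]pyran-4-one F8. A Stille acylation (PdCl2(PPh3)2 cat., THF, rt) with tert-butyl 3-chloro-3-oxopropanoate F9, freshly made from 3-tert-butoxy-3-oxopropanoic acid and oxalyl chloride with a trace of DMF, should then give 19 directly.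

**Further compounds**

F1 | step 8 | ethyl (3R)-3-[(S)-(tert-butyldimethylsilyloxy)(3,4-dimethoxyphenyl)methyl]-5-(trimethylsilyl)pent-4-ynoate | CCOC(=O)C[C@H](C#C[Si](C)(C)C)[C@H](O[Si](C)(C)C(C)(C)C)c1ccc(OC)c(OC)c1
F2 | step 8 | ethyl (3R)-2-acetyl-3-[(S)-(tert-butyldimethylsilyloxy)(3,4-dimethoxyphenyl)methyl]-5-(trimethylsilyl)pent-4-ynoate (C2 epimers) | CCOC(=O)C(C(C)=O)[C@H](C#C[Si](C)(C)C)[C@H](O[Si](C)(C)C(C)(C)C)c1ccc(OC)c(OC)c1
F3 | step 8 | ethyl (3R)-3-[(S)-(tert-butyldimethylsilyloxy)(3,4-dimethoxyphenyl)methyl]-2-[(E)-5-(3,4-dimethoxyphenyl)-3-oxopent-4-enoyl]-5-(trimethylsilyl)pent-4-ynoate | CCOC(=O)C(C(=O)CC(=O)/C=C/c1ccc(OC)c(OC)c1)[C@H](C#C[Si](C)(C)C)[C@H](O[Si](C)(C)C(C)(C)C)c1ccc(OC)c(OC)c1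
F4 | step 8 | 3-[(1S,2R)-1-(tert-butyldimethylsilyloxy)-1-(3,4-dimethoxyphenyl)-4-(trimethylsilyl)but-3-yn-2-yl]-6-[(E)-3,4-dimethoxystyryl]-4-hydroxy-2H-pyran-2-one | COc1ccc(/C=C/c2cc(O)c([C@H](C#C[Si](C)(C)C)[C@H](O[Si](C)(C)C(C)(C)C)c3ccc(OC)c(OC)c3)c(=O)o2)cc1OC
F5 | step 5 | ethyl (S)-3-hydroxy-5-(trimethylsilyl)pent-4-ynoate | CCOC(=O)C[C@H](O)C#C[Si](C)(C)C
F6 | step 5 | ethyl (S)-3-(methanesulfonyloxy)-5-(trimethylsilyl)pent-4-ynoate | CCOC(=O)C[C@H](OS(C)(=O)=O)C#C[Si](C)(C)C
F7 | step 5 | ethyl (3R)-3-[(R)-(3,4-dimethoxyphenyl)(hydroxy)methyl]-5-(trimethylsilyl)pent-4-ynoate (anti) | CCOC(=O)C[C@H](C#C[Si](C)(C)C)[C@@H](O)c1ccc(OC)c(OC)c1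
F8 | step 10 | (2S,3R)-2-(3,4-dimethoxyphenyl)-6-[(E)-3,4-dimethoxystyryl]-3-[(tributylstannyl)ethynyl]-2,3-dihydro-4H-furo[3,2-c]pyran-4-one | CCCC[Sn](CCCC)(CCCC)C#C[C@H]1c2c(cc(/C=C/c3ccc(OC)c(OC)c3)oc2=O)O[C@@H]1c1ccc(OC)c(OC)c1
F9 | step 10 | tert-butyl 3-chloro-3-oxopropanoate | CC(C)(C)OC(=O)CC(=O)Cl
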